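**Retrosynthetic overview**

- Putraflavone is cut at its only interflavone bond, C3'–C8''. C3' lies on ring B of the 7-O-methylapigenin (genkwanin) unit, ortho to the free 4'-OH; C8'' lies on ring A of the 4'''-O-methylapigenin (acacetin) unit, between the 7''-oxygen and the ring oxygen O1''. Both are innately nucleophilic aryl C–H carbons, so the bond is made by anodic dehydrogenative phenol–arene cross-coupling of two intact flavones, with no halide or boron handle.
- The arene half, 5,7-di-O-benzylacacetin, comes from phloroacetophenone by dibenzylation, Claisen–Schmidt condensation with 4-methoxybenzaldehyde and I2/DMSO closure of ring C.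
- The phenol half, 5-O-acetylgenkwanin, comes from the same phloroacetophenone by 4-O-methylation, polyanion C-aroylation, acid closure of ring C, 5-O-acetylation and debenzylation, so that the 4'-OH is its only free phenol.
- Ring order: rings A and B of both halves are bought as aromatic rings; ring C of each half is closed separately; the two flavones are joined last, then the acetate and the benzyl ethers are removed while both methyl ethers stay.

Key step: step 9

Remark: the target has no stereocentre and its C3'–C8'' axis is unassigned, so the axis is formed without control; locants with no or one prime refer to the genkwanin unit, those with two or three primes to the acacetin unit.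

**Route**

Step 1
Reactants: 1 2,4,6-trihydroxyacetophenone (phloroacetophenone)
Product: 2 1-[2,4-bis(benzyloxy)-6-hydroxyphenyl]ethanone
Conditions: BnBr (2.1 equiv), K2CO3 (2.2 equiv), DMF, rt
Reagents that add atoms: benzyl bromide, BrCc1ccccc1
Why: Williamson O-alkylation (SN2): carbonate ionises the hydroxyls that are not held in the hydrogen bond to the acetyl carbonyl, so the two benzyl groups should go to O4 and one ortho oxygen while the chelated hydroxyl remains.

Step 2
Reactants: 2 1-[2,4-bis(benzyloxy)-6-hydroxyphenyl]ethanone; 3 4-methoxybenzaldehyde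
Product: 4 (E)-1-[2,4-bis(benzyloxy)-6-hydroxyphenyl]-3-(4-methoxyphenyl)prop-2-en-1-one
Conditions: KOH (50% aq), EtOH, rt; then dilute HCl
Reagents that add atoms: none
Why: Claisen–Schmidt (crossed aldol) condensation: the acetophenone enolate adds to the non-enolisable aldehyde and E1cB dehydration should give the conjugated enone in its favoured E geometry.

Step 3
Reactants: 4 (E)-1-[2,4-bis(benzyloxy)-6-hydroxyphenyl]-3-(4-methoxyphenyl)prop-2-en-1-one
Product: 6 5,7-di-O-benzylacacetin, via racemic 5,7-bis(benzyloxy)-4'-methoxyflavanone 5 (not isolated)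
Conditions: I2 (0.1 equiv), DMSO, 120–130 °C
Reagents that add atoms: none
Why: Iodine-catalysed oxidative cyclisation of a 2'-hydroxychalcone: 6-endo-trig oxa-Michael addition of the 2'-OH gives flavanone 5, whose alpha-iodination and loss of HI give the flavone while DMSO reoxidises HI to I2; the racemic C2 centre of 5 is erased and ring C of the acacetin half is closed.

Step 4
Reactants: 1 2,4,6-trihydroxyacetophenone
Product: 7 1-(2,6-dihydroxy-4-methoxyphenyl)ethanone
Conditions: Me2SO4 (1.0 equiv), K2CO3 (1.0 equiv), acetone, rt to reflux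
Reagents that add atoms: dimethyl sulfate, COS(=O)(=O)OC
Why: Phenol O-methylation (SN2 on dimethyl sulfate): the 4-OH para to the acetyl group is the most acidic hydroxyl and cannot hydrogen-bond to the carbonyl, so one equivalent of electrophile should react there first.

Step 5
Reactants: 7 1-(2,6-dihydroxy-4-methoxyphenyl)ethanone; 8 4-(benzyloxy)benzoyl chloride
Product: 9 1-[4-(benzyloxy)phenyl]-3-(2,6-dihydroxy-4-methoxyphenyl)propane-1,3-dione
Conditions: LiN(SiMe3)2 (4.2 equiv), THF, −78 to −10 °C; then 8 (1.0 equiv), −78 °C to rt; aq HCl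
Reagents that add atoms: none
Why: Polyanion variant of the Baker–Venkataraman diketone synthesis (Claisen-type C-acylation): two equivalents of amide form the diphenoxide, a third forms the ketone enolate, whose carbon is the most nucleophilic site towards the acid chloride, and the fourth deprotonates the new 1,3-diketone and so stops a second acylation.

Step 6
Reactants: 9 1-[4-(benzyloxy)phenyl]-3-(2,6-dihydroxy-4-methoxyphenyl)propane-1,3-dione
Product: 10 4'-O-benzylgenkwanin [2-[4-(benzyloxy)phenyl]-5-hydroxy-7-methoxy-4H-chromen-4-one]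
Conditions: p-TsOH·H2O (0.2 equiv), toluene, reflux, Dean–Stark
Reagents that add atoms: none
Why: Acid-catalysed cyclodehydration: one of the two equivalent phenolic hydroxyls adds to the aroyl carbonyl (6-exo-trig) and loss of water gives the 4-pyranone, which closes ring C of the genkwanin half and leaves the other hydroxyl as the chelated 5-OH, the benzyl ether tolerating the sulfonic acid.

Step 7
Reactants: 10 4'-O-benzylgenkwanin
Product: 11 5-O-acetyl-4'-O-benzylgenkwanin [2-[4-(benzyloxy)phenyl]-7-methoxy-4-oxo-4H-chromen-5-yl acetate]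
Conditions: Ac2O (3 equiv), DMAP (0.2 equiv), pyridine, rt to 50 °C
Reagents that add atoms: acetic anhydride, CC(=O)OC(C)=O
Why: DMAP-catalysed acylation: the chelated 5-OH is the only hydroxyl and, although deactivated by its hydrogen bond to the C4 carbonyl, should be acetylated by the acylpyridinium species on gentle warming.

Step 8
Reactants: 11 5-O-acetyl-4'-O-benzylgenkwanin
Product: 12 5-O-acetylgenkwanin [2-(4-hydroxyphenyl)-7-methoxy-4-oxo-4H-chromen-5-yl acetate]
Conditions: H2 (1 atm), Pd/C (10 wt%), EtOAc/THF, rt
Reagents that add atoms: none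
Why: Catalytic hydrogenolysis of a benzyl aryl ether under neutral conditions, which should leave the aryl acetate, the methyl ether and the pyranone double bond untouched and free the 4'-OH as the only phenol.

Step 9
Reactants: 12 5-O-acetylgenkwanin; 6 5,7-di-O-benzylacacetin (3 equiv, surplus recovered)
Product: 13 5-O-acetyl-5'',7''-di-O-benzylputraflavone
Conditions: boron-doped diamond anode and cathode, undivided cell, constant current (ca. 3 mA cm−2, ca. 2.2 F per mol of 12), MeNBu3+ MeOSO3− (0.1 M), (CF3)2CHOH (HFIP), 50 °C
Reagents that add atoms: none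
Why: Proposed new method: proton-coupled anodic oxidation of the 4'-OH of 12, its only free phenol, should give an HFIP-solvated phenoxyl radical whose para carbon C1' is blocked by the pyranone and whose ortho carbons C3' and C5' are equivalent; C8 of the electron-rich ring A of 6 adds to this electrophilic radical, and a second electron and two protons are lost to rearomatise both rings while H2 is evolved at the cathode. The closest known reaction type is the anodic dehydrogenative phenol–arene cross-coupling on boron-doped diamond in HFIP, established for alkyl- and alkoxyphenols with polyalkoxyarenes but not for a phenol conjugated to a pyranone nor for ring A of a flavone as the arene. No ring closes and no stereocentre forms; the C3'–C8'' axis, unassigned in the target, is left uncontrolled. Cross-coupling over homo-coupling should be secured by the lower oxidation potential of the phenol against the phenol-free arene 6, by the threefold excess of 6, and by the 5-acetate, which makes ring A of 12 a much poorer nucleophile than the dibenzyloxy ring A of 6. C8 over C6 of 6 should follow from the usual preference of 5,7-dialkoxyflavones for electrophilic attack at C8, which has one benzyloxy neighbour and the tied-back ring oxygen whereas C6 lies between two benzyloxy groups, and ring B of 6 is deactivated by conjugation to the pyranone. The electrode can reach the potential that this acceptor-substituted phenol needs, and HFIP should shield the twisted product and the benzyl ethers from over-oxidation.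

Step 10
Reactants: 13 5-O-acetyl-5'',7''-di-O-benzylputraflavone
Product: 14 5'',7''-di-O-benzylputraflavone
Conditions: K2CO3 (0.5 equiv), MeOH/THF, 0 °C to rt; aq NH4Cl
Reagents that add atoms: none
Why: Base-catalysed transesterification (methanolysis) of the aryl acetate, activated by the peri carbonyl, which should free the chelated 5-OH without touching the benzyl and methyl ethers or opening the pyranones.

Step 11
Reactants: 14 5'',7''-di-O-benzylputraflavone
Product: 15 putraflavone
Conditions: H2 (1 atm), Pd/C (10 wt%), THF/MeOH, rt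
Reagents that add atoms: none
Why: Catalytic hydrogenolysis of the two benzyl aryl ethers should free the 5''- and 7''-hydroxyls, while the aryl methyl ethers at C7 and C4''' are inert to H2 on Pd/C.

**Compound list**

1 | 2,4,6-trihydroxyacetophenone (phloroacetophenone) | CC(=O)c1c(O)cc(O)cc1O | starting material
2 | 1-[2,4-bis(benzyloxy)-6-hydroxyphenyl]ethanone | CC(=O)c1c(O)cc(OCc2ccccc2)cc1OCc1ccccc1 | intermediate
3 | 4-methoxybenzaldehyde | COc1ccc(C=O)cc1 | starting material
4 | (E)-1-[2,4-bis(benzyloxy)-6-hydroxyphenyl]-3-(4-methoxyphenyl)prop-2-en-1-one | COc1ccc(/C=C/C(=O)c2c(O)cc(OCc3ccccc3)cc2OCc2ccccc2)cc1 | intermediate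
5 | racemic 5,7-bis(benzyloxy)-2-(4-methoxyphenyl)chroman-4-one (flavanone, not isolated) | COc1ccc(C2CC(=O)c3c(OCc4ccccc4)cc(OCc4ccccc4)cc3O2)cc1 | intermediate
6 | 5,7-bis(benzyloxy)-2-(4-methoxyphenyl)-4H-chromen-4-one (5,7-di-O-benzylacacetin) | COc1ccc(-c2cc(=O)c3c(OCc4ccccc4)cc(OCc4ccccc4)cc3o2)cc1 | intermediate
7 | 1-(2,6-dihydroxy-4-methoxyphenyl)ethanone | CC(=O)c1c(O)cc(OC)cc1O | intermediate
8 | 4-(benzyloxy)benzoyl chloride | O=C(Cl)c1ccc(OCc2ccccc2)cc1 | starting material
9 | 1-[4-(benzyloxy)phenyl]-3-(2,6-dihydroxy-4-methoxyphenyl)propane-1,3-dione | COc1cc(O)c(C(=O)CC(=O)c2ccc(OCc3ccccc3)cc2)c(O)c1 | intermediate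
10 | 2-[4-(benzyloxy)phenyl]-5-hydroxy-7-methoxy-4H-chromen-4-one (4'-O-benzylgenkwanin) | COc1cc(O)c2c(=O)cc(-c3ccc(OCc4ccccc4)cc3)oc2c1 | intermediate
11 | 2-[4-(benzyloxy)phenyl]-7-methoxy-4-oxo-4H-chromen-5-yl acetate (5-O-acetyl-4'-O-benzylgenkwanin) | COc1cc(OC(C)=O)c2c(=O)cc(-c3ccc(OCc4ccccc4)cc3)oc2c1 | intermediate
12 | 2-(4-hydroxyphenyl)-7-methoxy-4-oxo-4H-chromen-5-yl acetate (5-O-acetylgenkwanin) | COc1cc(OC(C)=O)c2c(=O)cc(-c3ccc(O)cc3)oc2c1 | intermediate
13 | 2-{3-[5,7-bis(benzyloxy)-2-(4-methoxyphenyl)-4-oxo-4H-chromen-8-yl]-4-hydroxyphenyl}-7-methoxy-4-oxo-4H-chromen-5-yl acetate (5-O-acetyl-5'',7''-di-O-benzylputraflavone) | COc1ccc(-c2cc(=O)c3c(OCc4ccccc4)cc(OCc4ccccc4)c(-c4cc(-c5cc(=O)c6c(OC(C)=O)cc(OC)cc6o5)ccc4O)c3o2)cc1 | intermediate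
14 | 5,7-bis(benzyloxy)-8-[2-hydroxy-5-(5-hydroxy-7-methoxy-4-oxo-4H-chromen-2-yl)phenyl]-2-(4-methoxyphenyl)-4H-chromen-4-one (5'',7''-di-O-benzylputraflavone) | COc1ccc(-c2cc(=O)c3c(OCc4ccccc4)cc(OCc4ccccc4)c(-c4cc(-c5cc(=O)c6c(O)cc(OC)cc6o5)ccc4O)c3o2)cc1 | intermediate
15 | putraflavone (7,4'''-di-O-methylamentoflavone) | COc1ccc(-c2cc(=O)c3c(O)cc(O)c(-c4cc(-c5cc(=O)c6c(O)cc(OC)cc6o5)ccc4O)c3o2)cc1 | target

**Step count**

Total: 11 steps. Longest linear sequence: 8 steps (steps 4, 5, 6, 7, 8, 9, 10, 11); the arene branch (steps 1–3) joins at step 9.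

**Steps most likely to fail**

1. Step 9 (proposed new method). The phenoxyl radical may be consumed by homo-coupling, the arene may be attacked at C6'' or on ring B, or the benzyl ethers may be degraded at the anode, so the cross-coupled biaryl may not form selectively. The fallback makes the same C3'–C8'' bond by Suzuki–Miyaura coupling.
   - Setting out from 6, electrophilic iodination (N-iodosuccinimide, cat. CF3CO2H, MeCN, rt) should give 8-iodo-5,7-di-O-benzylacacetin F1, C8 being the usual site of halogenation in 5,7-dialkoxyflavones.
   - Setting out from 12, ortho-iodination of the only free phenol (N-iodosuccinimide, cat. p-TsOH, MeCN, rt) should give 5-O-acetyl-3'-iodogenkwanin F2; the acetate keeps ring A from competing.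
   - Miyaura borylation of F2 (B2pin2, PdCl2(dppf), KOAc, dioxane, 90 °C) should give 5-O-acetyl-3'-(4,4,5,5-tetramethyl-1,3,2-dioxaborolan-2-yl)genkwanin F3.
   - Coupling of F3 with F1 (Pd(PPh3)4, aq K2CO3, DMF, 90 °C) should form the biaryl. The aqueous carbonate is expected to hydrolyse the 5-acetate in the same pot, so the route is re-entered at 14; any acetate that survives is removed under the conditions of step 10.

2. Step 3. HI formed in the iodine cycle may cleave the 5-O-benzyl ether peri to the carbonyl, or iodine may substitute ring A during the hot oxidative cyclisation. The fallback builds the pyranone from a 1,3-diketone with no oxidant. Setting out from 2 (chalcone 4 is bypassed), C-aroylation of the lithium dianion (LiN(SiMe3)2, 3 equiv, THF, −78 °C to rt) with 4-methoxybenzoyl chloride should give 1-[2,4-bis(benzyloxy)-6-hydroxyphenyl]-3-(4-methoxyphenyl)propane-1,3-dione F4. Acid cyclodehydration (p-TsOH·H2O, toluene, reflux) then returns to the route at 6.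

3. Step 5. O-aroylation of the phenoxides or a second aroylation may compete with C-acylation of the poorly soluble trilithium species. The fallback is the classical two-stage Baker–Venkataraman sequence. Setting out from 7, O-aroylation with 8 (1 equiv, pyridine, 0 °C to rt) should give the mono-ester 2-acetyl-3-hydroxy-5-methoxyphenyl 4-(benzyloxy)benzoate F5, the second hydroxyl being chelated and slower to acylate. KOH in pyridine at 50 °C then drives the intramolecular O-to-C acyl shift (enolate attack on the ester), and acidic work-up returns to the route at 9.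

**Further compounds**

F1 | step 9 | 5,7-bis(benzyloxy)-8-iodo-2-(4-methoxyphenyl)-4H-chromen-4-one (8-iodo-5,7-di-O-benzylacacetin) | COc1ccc(-c2cc(=O)c3c(OCc4ccccc4)cc(OCc4ccccc4)c(I)c3o2)cc1
F2 | step 9 | 2-(4-hydroxy-3-iodophenyl)-7-methoxy-4-oxo-4H-chromen-5-yl acetate (5-O-acetyl-3'-iodogenkwanin) | COc1cc(OC(C)=O)c2c(=O)cc(-c3ccc(O)c(I)c3)oc2c1
F3 | step 9 | 2-[4-hydroxy-3-(4,4,5,5-tetramethyl-1,3,2-dioxaborolan-2-yl)phenyl]-7-methoxy-4-oxo-4H-chromen-5-yl acetate | COc1cc(OC(C)=O)c2c(=O)cc(-c3ccc(O)c(B4OC(C)(C)C(C)(C)O4)c3)oc2c1
F4 | step 3 | 1-[2,4-bis(benzyloxy)-6-hydroxyphenyl]-3-(4-methoxyphenyl)propane-1,3-dione | COc1ccc(C(=O)CC(=O)c2c(O)cc(OCc3ccccc3)cc2OCc2ccccc2)cc1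
F5 | step 5 | 2-acetyl-3-hydroxy-5-methoxyphenyl 4-(benzyloxy)benzoate | CC(=O)c1c(O)cc(OC)cc1OC(=O)c1ccc(OCc2ccccc2)cc1
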